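**Strategy.** The route rests on cutting the C1–C10 bond, the edge shared by the cyclohexane (C1, C10–C14) and the cyclodecene (C1–C10) rings, which leaves a 14-membered cembranoid carbocycle as in the presumed biosynthesis. In one operation a Lewis acid opens the C1–C2 vinyl epoxide of macrocycle 29 at its tertiary allylic carbon, the C10=C11 alkene attacks C1 across the ring, and the C20 carbamate captures the C11 cation: both carbocycles close and C1, C2, C10 and C11 are fixed. The precursor 29 is assembled from three fragments by a Nozaki–Hiyama–Kishi coupling, a Z-selective Wittig reaction and a macrocyclising Horner–Wadsworth–Emmons olefination.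

Key step: step 22

Assumption: briarane numbering is used throughout (ring carbons C1–C14, C15 methyl on C1, C16 on C5, lactone C17–C19 with C18 methyl, C20 on C11); the α face is the face of H-10.

**Fragment with the C1–C2 epoxide (C1–C4, C14, C15)**

Step 1
Reactants: 1 5-bromo-2-methylpent-2-ene
Product: 2 (E)-5-bromo-2-methylpent-2-en-1-ol
Conditions: SeO2 (cat.), t-BuOOH, salicylic acid (cat.), CH2Cl2, rt
Reagents that add atoms: tert-butyl hydroperoxide CC(C)(C)OO
Why: SeO2 allylic oxidation (ene reaction, then [2,3]-shift) of a trisubstituted alkene should oxidise the (E)-methyl group selectively.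

Step 2
Reactants: 2 (E)-5-bromo-2-methylpent-2-en-1-ol
Product: 3 [(2S,3S)-3-(2-bromoethyl)-2-methyloxiran-2-yl]methanol
Conditions: Ti(OiPr)4 (cat.), L-(+)-diethyl tartrate, t-BuOOH, 4 Å molecular sieves, CH2Cl2, −20 °C
Reagents that add atoms: tert-butyl hydroperoxide CC(C)(C)OO
Why: Sharpless asymmetric epoxidation; the L-(+)-tartrate should deliver oxygen to the face that gives the (2S,3S)-epoxide, which fixes the later C1 and C2.

Step 3
Reactants: 3 [(2S,3S)-3-(2-bromoethyl)-2-methyloxiran-2-yl]methanol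
Product: 4 (2R,3S)-3-(2-bromoethyl)-2-methyloxirane-2-carbaldehyde
Conditions: Dess–Martin periodinane, NaHCO3, CH2Cl2, 0 °C to rt
Reagents that add atoms: none
Why: Dess–Martin oxidation of a primary epoxy alcohol should leave the epoxide and the bromide untouched.

**Vinyl iodide fragment (C10–C13, C20)**

Step 4
Reactants: 5 prop-2-yn-1-ol
Product: 7 (Z)-2-(iodomethylidene)but-3-en-1-ol, via vinylmagnesium chelate 6 (not isolated)
Conditions: CH2=CHMgBr (2.5 equiv), CuI (10 mol%), THF, −10 °C to rt; then I2, −78 °C to rt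
Reagents that add atoms: vinylmagnesium bromide C=C[Mg]Br; iodine II
Why: Copper-catalysed anti-carbomagnesiation of the propargylic alkoxide should place the vinyl group on the internal carbon and magnesium cis to the CH2O group, and iodinolysis with retention should give the Z-iodide.

Step 5
Reactants: 7 (Z)-2-(iodomethylidene)but-3-en-1-ol
Product: 8 (Z)-2-(iodomethylidene)but-3-en-1-yl dimethylcarbamate
Conditions: NaH, THF, 0 °C; Me2NCOCl, 0 °C to rt
Reagents that add atoms: dimethylcarbamoyl chloride CN(C)C(Cl)=O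
Why: O-acylation of the sodium alkoxide installs the carbamate that later terminates the key cyclisation.

Step 6
Reactants: 8 (Z)-2-(iodomethylidene)but-3-en-1-yl dimethylcarbamate
Product: 10 (Z)-4-hydroxy-2-(iodomethylidene)butyl dimethylcarbamate, via B-alkyl-9-BBN adduct 9 (not isolated)
Conditions: 9-BBN, THF, 0 °C to rt; then H2O2, aq. NaOH, 0 °C
Reagents that add atoms: hydrogen peroxide OO
Why: Hydroboration–oxidation; 9-BBN should add to the monosubstituted terminus of the diene only, the iodoalkene being hindered and deactivated.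

Step 7
Reactants: 10 (Z)-4-hydroxy-2-(iodomethylidene)butyl dimethylcarbamate
Product: 11 (Z)-4-chloro-2-(iodomethylidene)butyl dimethylcarbamate
Conditions: PPh3, N-chlorosuccinimide, CH2Cl2, 0 °C to rt
Reagents that add atoms: N-chlorosuccinimide ClN1C(=O)CCC1=O
Why: Appel-type chlorination of the primary alcohol by SN2 displacement of the alkoxyphosphonium.

**Main line: lactone fragment (C6–C9, C17–C19), assembly and end game**

Step 8
Reactants: 12 but-2-yne-1,4-diol
Product: 13 4-[(4-methoxybenzyl)oxy]but-2-yn-1-ol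
Conditions: NaH (1.0 equiv), 4-methoxybenzyl chloride, Bu4NI (cat.), THF–DMF, 0 °C to rt
Reagents that add atoms: 4-methoxybenzyl chloride COc1ccc(CCl)cc1
Why: Williamson mono-etherification of the symmetrical diol with one equivalent of base.

Step 9
Reactants: 13 4-[(4-methoxybenzyl)oxy]but-2-yn-1-ol
Product: 15 (Z)-2-iodo-4-[(4-methoxybenzyl)oxy]but-2-en-1-ol, via (Z)-2-tributylstannyl alkenol 14 (not isolated)
Conditions: Bu3SnH, [Cp*RuCl]4 (cat.), CH2Cl2, rt; then I2, 0 °C
Reagents that add atoms: iodine II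
Why: Hydroxyl-directed ruthenium-catalysed trans-hydrostannation should put tin on the alkyne carbon next to the free OH (the later C8), and tin–iodine exchange with retention should give the iodide with C9 trans to C6.

Step 10
Reactants: 15 (Z)-2-iodo-4-[(4-methoxybenzyl)oxy]but-2-en-1-ol
Product: 16 tert-butyl (E)-3-(hydroxymethyl)-5-[(4-methoxybenzyl)oxy]pent-3-enoate
Conditions: BrZnCH2CO2t-Bu (from tert-butyl bromoacetate and Zn, 2.5 equiv), Pd(PPh3)4 (5 mol%), THF, 50 °C
Reagents that add atoms: tert-butyl bromoacetate BrCC(=O)OC(C)(C)C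
Why: Negishi-type cross-coupling of a Reformatsky reagent with the vinyl iodide should form C8–C17 with retention of alkene geometry.

Step 11
Reactants: 16 tert-butyl (E)-3-(hydroxymethyl)-5-[(4-methoxybenzyl)oxy]pent-3-enoate
Product: 18 (4R,5S)-4-hydroxy-4-(hydroxymethyl)-5-{[(4-methoxybenzyl)oxy]methyl}oxolan-2-one, via (2R,3R)-epoxy alcohol 17 (not isolated)
Conditions: Ti(OiPr)4 (cat.), D-(−)-diethyl tartrate, t-BuOOH, 4 Å molecular sieves, CH2Cl2, −20 °C; then crude product, camphorsulfonic acid (cat.), CH2Cl2, 0 °C to rt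
Reagents that add atoms: tert-butyl hydroperoxide CC(C)(C)OO
Why: Sharpless asymmetric epoxidation with the D-(−)-tartrate should set C7 and C8, and acid should let the tert-butyl ester carbonyl open the epoxide at C7 with inversion (loss of isobutene), giving the γ-lactone with the tertiary 8-OH cis to C6.

Step 12
Reactants: 18 lactone diol
Product: 19 (2S,3S)-3-hydroxy-2-{[(4-methoxybenzyl)oxy]methyl}-5-oxooxolane-3-carbaldehyde
Conditions: TEMPO (cat.), PhI(OAc)2, CH2Cl2, rt
Reagents that add atoms: none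
Why: Oxoammonium oxidation is selective for the primary alcohol and should neither touch the tertiary hydroxyl nor cleave the diol.

Step 13
Reactants: 19 lactone aldehyde; 11 (Z)-4-chloro-2-(iodomethylidene)butyl dimethylcarbamate
Product: 20 (4R,5S)-4-[(1S,2Z)-5-chloro-3-{[(dimethylcarbamoyl)oxy]methyl}-1-hydroxypent-2-en-1-yl]-4-hydroxy-5-{[(4-methoxybenzyl)oxy]methyl}oxolan-2-one
Conditions: CrCl2 (4 equiv), NiCl2 (cat.), chiral oxazoline sulfonamide ligand N-[2-(4-isopropyl-4,5-dihydrooxazol-2-yl)-6-methylphenyl]methanesulfonamide (antipode chosen for the 9S carbinol), Et3N, THF, rt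
Reagents that add atoms: none
Why: Nozaki–Hiyama–Kishi coupling; the alkenylchromium formed with retention of geometry should add to the aldehyde under control of the chiral sulfonamide ligand to set C9 (S), the lactone, carbamate and alkyl chloride being inert to divalent chromium.

Step 14
Reactants: 20 lactone diol alkene
Product: 21 8,9-bis(triethylsilyl) ether of 20
Conditions: Et3SiOTf, 2,6-lutidine, CH2Cl2, −78 to 0 °C
Reagents that add atoms: triethylsilyl trifluoromethanesulfonate CC[Si](CC)(CC)OS(=O)(=O)C(F)(F)F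
Why: The silyl triflate should silylate both the secondary and the tertiary hydroxyl, which blocks retro-aldol cleavage and oxygen participation later.

Step 15
Reactants: 21 bis-silyl lactone
Product: 22 17-methyl lactone (17R; methyl cis to the 8-oxygen and trans to C9)
Conditions: LiN(i-Pr)2, THF, −78 °C; MeI, −78 to −40 °C
Reagents that add atoms: iodomethane CI
Why: Alkylation of the lactone lithium enolate; methyl iodide should enter anti to the branched C9 side chain on the adjacent quaternary carbon, which sets C17.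

Step 16
Reactants: 22 17-methyl lactone chloride
Product: 23 triphenylphosphonium iodide of 22 (phosphorus on C13)
Conditions: PPh3, NaI, MeCN, 80 °C
Reagents that add atoms: triphenylphosphine c1ccccc1P(c1ccccc1)c1ccccc1; sodium iodide [Na+].[I-]
Why: Finkelstein exchange followed by SN2 quaternisation of triphenylphosphine at the primary carbon.

Step 17
Reactants: 23 phosphonium iodide; 4 (2R,3S)-3-(2-bromoethyl)-2-methyloxirane-2-carbaldehyde
Product: 25 (13Z)-vinyl epoxide bromide (C1–C4 epoxide chain joined to the lactone fragment), via phosphonium ylide 24 (not isolated)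
Conditions: NaN(SiMe3)2 (1.0 equiv), THF, −78 °C; then 4, −78 to −20 °C
Reagents that add atoms: none
Why: Wittig olefination of a non-stabilised ylide under lithium-free conditions should give the Z-alkene C13=C14, the aldehyde reacting far faster than the primary bromide.

Step 18
Reactants: 25 vinyl epoxide bromide
Product: 26 allyl 2-(diethoxyphosphoryl)alkanoate (bromide replaced by CH[P(O)(OEt)2]CO2allyl; C5 epimers)
Conditions: allyl diethylphosphonoacetate (3 equiv), NaH, Bu4NI (cat.), DMF, 0 to 50 °C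
Reagents that add atoms: allyl 2-(diethoxyphosphoryl)acetate C=CCOC(=O)CP(=O)(OCC)OCC
Why: SN2 alkylation of the stabilised phosphonate carbanion by the primary bromide forms C4–C5; the C5 stereocentre is lost in step 21.

Step 19
Reactants: 26 phosphonate PMB ether
Product: 27 phosphonate primary alcohol (free C6–OH)
Conditions: DDQ, CH2Cl2–pH 7 buffer, 0 °C
Reagents that add atoms: none
Why: Oxidative cleavage of the 4-methoxybenzyl ether by DDQ should spare the silyl ethers, the vinyl epoxide and the carbamate.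

Step 20
Reactants: 27 phosphonate alcohol
Product: 28 phosphonate aldehyde (C6 aldehyde)
Conditions: Dess–Martin periodinane, NaHCO3, CH2Cl2, 0 °C
Reagents that add atoms: none
Why: Buffered Dess–Martin oxidation should give the α-acyloxy aldehyde without epimerising C7.

Step 21
Reactants: 28 phosphonate aldehyde
Product: 29 14-membered macrocycle ((5E)-enoate with allyl ester C16; lactone; 8,9-bis-OTES; (10Z)-alkene bearing CH2OC(O)NMe2; (13Z)-alkene; C1–C2 epoxide)
Conditions: LiCl, i-Pr2NEt, MeCN, rt, 1 mM (slow addition)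
Reagents that add atoms: none
Why: Intramolecular Horner–Wadsworth–Emmons olefination under mild LiCl–amine conditions should close the 14-membered ring and give the E-enoate (ester trans to C7), as α-substituted phosphonoacetates usually do.

Step 22
Reactants: 29 macrocycle
Product: 31 briarane core (2-OH; 11,20-cyclic carbonate; 13-ene; 8,9-bis-OTES; allyl 16-oate), via cyclic iminium carbonate 30 (not isolated)
Conditions: BF3·OEt2 (2.2 equiv), CH2Cl2, −78 °C, 3 mM; then sat. aq. NaHCO3, 0 °C to rt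
Reagents that add atoms: water O
Why: BF3 ionises the vinyl epoxide at the tertiary allylic carbon C1 (oxygen stays on C2), C10 of the C10=C11 alkene attacks C1 anti to the departing oxygen through a chair-like transannular transition state, and the carbonyl oxygen of the C20 dimethylcarbamate traps the tertiary C11 cation as a cyclic iminium carbonate that water converts into the carbonate. The closest known reaction types are Lewis-acid epoxide-initiated cation–olefin cyclisations, transannular cyclisations of cembrane and germacrane epoxides, and carbamate- or carbonate-terminated cationic cyclisations. The cyclohexene closes in a 6-endo mode onto the allyl cation terminus across the Z-C13=C14 tether, the same bond divides the 14-membered ring to leave the ten-membered carbocycle, and the dioxolanone closes 5-exo at C11. C1 is set by inversion of the epoxide carbon from step 2 and C2 is retained, C10 should follow from the chair with C2 and C9 pseudo-equatorial (H-10 trans to C15), and C11 from anti addition across the alkene, which places its oxygen equatorial on the α face. The step needs C10=C11 to react in preference to C5=C6 and to hydride shift or proton loss: C5=C6 is an enoate with a γ-acyloxy group and thus a poor π-nucleophile, the silyl ethers at O8 and O9 are weak competitors, and the carbamate participates as the cation develops.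

Step 23
Reactants: 31 cyclic carbonate
Product: 32 11,20-diol
Conditions: K2CO3 (0.3 equiv), MeOH, 0 °C
Reagents that add atoms: none
Why: Base-catalysed methanolysis of the five-membered cyclic carbonate should be much faster than transesterification of the hindered allyl enoate.

Step 24
Reactants: 32 11,20-diol
Product: 34 11,20-epoxide (oxygen α, C20 β), via primary tosylate 33 (not isolated)
Conditions: TsCl, Et3N, Me3N·HCl (cat.), CH2Cl2, 0 °C; then K2CO3, MeOH, 0 °C
Reagents that add atoms: none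
Why: Selective sulfonylation of the primary hydroxyl and intramolecular Williamson closure by the tertiary alkoxide form the spiro-epoxide with retention at C11.

Step 25
Reactants: 34 epoxide bis-silyl ether
Product: 35 2,8,9-triol
Conditions: Bu4NF, AcOH, THF, 0 °C to rt
Reagents that add atoms: none
Why: Fluoride desilylation buffered with acetic acid should spare the epoxide, the lactone and the allyl ester.

Step 26
Reactants: 35 triol
Product: 36 2,9-diacetate (8-OH free)
Conditions: Ac2O, pyridine, DMAP (cat.), CH2Cl2, 0 °C to rt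
Reagents that add atoms: acetic anhydride CC(=O)OC(C)=O
Why: Acylation of the two secondary hydroxyls; the tertiary 8-OH should not react under these conditions.

Step 27
Reactants: 36 2,9-diacetate
Product: 37 12α-alcohol (allylic to C13=C14)
Conditions: SeO2 (cat.), t-BuOOH, 1,2-dichloroethane, 50 °C
Reagents that add atoms: tert-butyl hydroperoxide CC(C)(C)OO
Why: SeO2 allylic hydroxylation (ene reaction, then [2,3]-shift) returns oxygen to C12, the only allylic CH2 of C13=C14, and should do so on the α face opposite the axial C15 methyl, while the enoate alkene is inert.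

Step 28
Reactants: 37 12α-alcohol
Product: 40 12-O-triethylsilyl 13α,14α-diol, via osmate ester 38 (not isolated), via silylated osmate ester 39 (not isolated)
Conditions: OsO4 (1.05 equiv), TMEDA, CH2Cl2, −78 °C; then Et3SiOTf, 2,6-lutidine, −78 to 0 °C; then ethylenediamine, rt
Reagents that add atoms: osmium tetroxide O=[Os](=O)(=O)=O; triethylsilyl trifluoromethanesulfonate CC[Si](CC)(CC)OS(=O)(=O)C(F)(F)F
Why: Hydrogen-bond-directed dihydroxylation by OsO4·TMEDA should add syn to the allylic 12-OH (α face) and only to that alkene, and the hexavalent osmium glycolate ester masks the new diol while the 12-OH is silylated before ligand exchange frees the diol.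

Step 29
Reactants: 40 12-O-silyl diol
Product: 41 2,9,13,14-tetraacetate 12-O-triethylsilyl ether
Conditions: Ac2O, pyridine, DMAP, CH2Cl2, rt
Reagents that add atoms: acetic anhydride CC(=O)OC(C)=O
Why: Acetylation of the 13,14-diol while O12 is silylated differentiates the three contiguous cis oxygens.

Step 30
Reactants: 41 silyl ether
Product: 42 12-alcohol tetraacetate (allyl 16-oate)
Conditions: Bu4NF, AcOH, THF, 0 °C
Reagents that add atoms: none
Why: Buffered fluoride desilylation should free the 12-OH without acetyl migration.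

Step 31
Reactants: 42 allyl ester
Product: 43 16-oic acid
Conditions: Pd(PPh3)4 (5 mol%), morpholine, THF, rt
Reagents that add atoms: none
Why: Tsuji–Trost-type deallylation: zerovalent palladium ionises the allyl ester and morpholine traps the allyl group, the hindered allylic lactone C7–O bond reacting far more slowly.

Step 32
Reactants: 43 16-oic acid
Product: 45 16-alcohol, via mixed isobutyl carbonic anhydride 44 (not isolated)
Conditions: i-BuOCOCl, N-methylmorpholine, THF, −15 °C; then NaBH4, H2O, 0 °C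
Reagents that add atoms: none
Why: Mixed-anhydride activation followed by borohydride reduction is chemoselective for the carboxylic acid over lactone, acetates and epoxide.

Step 33
Reactants: 45 16-alcohol
Product: 46 CNP0330408.1
Conditions: N-chlorosuccinimide, Me2S, CH2Cl2, −20 to 0 °C
Reagents that add atoms: N-chlorosuccinimide ClN1C(=O)CCC1=O
Why: Corey–Kim chlorination converts the primary allylic alcohol into the chloride by SN2 attack of chloride on the alkoxysulfonium salt, leaving the hindered 12-OH and tertiary 8-OH untouched.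

**Compound list**

1 | 5-bromo-2-methylpent-2-ene | CC(C)=CCCBr | starting material
2 | (E)-5-bromo-2-methylpent-2-en-1-ol | OC/C(C)=C/CCBr | intermediate
3 | [(2S,3S)-3-(2-bromoethyl)-2-methyloxiran-2-yl]methanol | OC[C@]1(C)O[C@H]1CCBr | intermediate
4 | (2R,3S)-3-(2-bromoethyl)-2-methyloxirane-2-carbaldehyde | O=C[C@]1(C)O[C@H]1CCBr | intermediate
5 | prop-2-yn-1-ol | C#CCO | starting material
6 | 4-vinyl-2,5-dihydro-1,2-oxamagnesole chelate | C=CC1=C[Mg]OC1 | intermediate (not isolated)
7 | (Z)-2-(iodomethylidene)but-3-en-1-ol | OC/C(C=C)=C\I | intermediate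
8 | (Z)-2-(iodomethylidene)but-3-en-1-yl dimethylcarbamate | CN(C)C(=O)OC/C(C=C)=C\I | intermediate
9 | B-alkyl-9-BBN adduct of 8 (boron on C13) | CN(C)C(=O)OC/C(CCB1C2CCCC1CCC2)=C\I | intermediate (not isolated)
10 | (Z)-4-hydroxy-2-(iodomethylidene)butyl dimethylcarbamate | CN(C)C(=O)OC/C(CCO)=C\I | intermediate
11 | (Z)-4-chloro-2-(iodomethylidene)butyl dimethylcarbamate | CN(C)C(=O)OC/C(CCCl)=C\I | intermediate
12 | but-2-yne-1,4-diol | OCC#CCO | starting material
13 | 4-[(4-methoxybenzyl)oxy]but-2-yn-1-ol | OCC#CCOCc1ccc(OC)cc1 | intermediate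
14 | (Z)-4-[(4-methoxybenzyl)oxy]-2-(tributylstannyl)but-2-en-1-ol | OC/C([Sn](CCCC)(CCCC)CCCC)=C/COCc1ccc(OC)cc1 | intermediate (not isolated)
15 | (Z)-2-iodo-4-[(4-methoxybenzyl)oxy]but-2-en-1-ol | OC/C(I)=C/COCc1ccc(OC)cc1 | intermediate
16 | tert-butyl (E)-3-(hydroxymethyl)-5-[(4-methoxybenzyl)oxy]pent-3-enoate | OC/C(CC(=O)OC(C)(C)C)=C/COCc1ccc(OC)cc1 | intermediate
17 | tert-butyl 2-[(2R,3R)-2-(hydroxymethyl)-3-{[(4-methoxybenzyl)oxy]methyl}oxiran-2-yl]acetate | OC[C@@]1(CC(=O)OC(C)(C)C)O[C@@H]1COCc2ccc(OC)cc2 | intermediate (not isolated)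
18 | (4R,5S)-4-hydroxy-4-(hydroxymethyl)-5-{[(4-methoxybenzyl)oxy]methyl}oxolan-2-one | OC[C@@]1(O)[C@H](COCc2ccc(OC)cc2)OC(=O)C1 | intermediate
19 | (2S,3S)-3-hydroxy-2-{[(4-methoxybenzyl)oxy]methyl}-5-oxooxolane-3-carbaldehyde | O=C[C@@]1(O)[C@H](COCc2ccc(OC)cc2)OC(=O)C1 | intermediate
20 | (4R,5S)-4-[(1S,2Z)-5-chloro-3-{[(dimethylcarbamoyl)oxy]methyl}-1-hydroxypent-2-en-1-yl]-4-hydroxy-5-{[(4-methoxybenzyl)oxy]methyl}oxolan-2-one | ClCC/C(COC(=O)N(C)C)=C/[C@H](O)[C@@]1(O)[C@H](COCc2ccc(OC)cc2)OC(=O)C1 | intermediate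
21 | 8,9-bis(triethylsilyl) ether of 20 | ClCC/C(COC(=O)N(C)C)=C/[C@H](O[Si](CC)(CC)CC)[C@@]1(O[Si](CC)(CC)CC)[C@H](COCc2ccc(OC)cc2)OC(=O)C1 | intermediate
22 | 17R-methyl lactone (21 with the C18 methyl on C17, cis to O8) | ClCC/C(COC(=O)N(C)C)=C/[C@H](O[Si](CC)(CC)CC)[C@@]1(O[Si](CC)(CC)CC)[C@H](COCc2ccc(OC)cc2)OC(=O)[C@@H]1C | intermediate
23 | C13 triphenylphosphonium iodide of 22 | [I-].c1ccccc1[P+](c1ccccc1)(c1ccccc1)CC/C(COC(=O)N(C)C)=C/[C@H](O[Si](CC)(CC)CC)[C@@]1(O[Si](CC)(CC)CC)[C@H](COCc2ccc(OC)cc2)OC(=O)[C@@H]1C | intermediate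
24 | phosphonium ylide of 23 | c1ccccc1P(c1ccccc1)(c1ccccc1)=CC/C(COC(=O)N(C)C)=C/[C@H](O[Si](CC)(CC)CC)[C@@]1(O[Si](CC)(CC)CC)[C@H](COCc2ccc(OC)cc2)OC(=O)[C@@H]1C | intermediate (not isolated)
25 | (13Z)-vinyl epoxide bromide (C4 bromide, C1–C2 epoxide, C6 PMB ether) | BrCC[C@@H]1O[C@@]1(C)/C=C\C/C(COC(=O)N(C)C)=C/[C@H](O[Si](CC)(CC)CC)[C@@]2(O[Si](CC)(CC)CC)[C@H](COCc3ccc(OC)cc3)OC(=O)[C@@H]2C | intermediate
26 | allyl phosphonoacetate of 25 (C5 epimers) | C=CCOC(=O)C(P(=O)(OCC)OCC)CC[C@@H]1O[C@@]1(C)/C=C\C/C(COC(=O)N(C)C)=C/[C@H](O[Si](CC)(CC)CC)[C@@]2(O[Si](CC)(CC)CC)[C@H](COCc3ccc(OC)cc3)OC(=O)[C@@H]2C | intermediate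
27 | phosphonate with free C6 alcohol | C=CCOC(=O)C(P(=O)(OCC)OCC)CC[C@@H]1O[C@@]1(C)/C=C\C/C(COC(=O)N(C)C)=C/[C@H](O[Si](CC)(CC)CC)[C@@]2(O[Si](CC)(CC)CC)[C@H](CO)OC(=O)[C@@H]2C | intermediate
28 | phosphonate C6 aldehyde | C=CCOC(=O)C(P(=O)(OCC)OCC)CC[C@@H]1O[C@@]1(C)/C=C\C/C(COC(=O)N(C)C)=C/[C@H](O[Si](CC)(CC)CC)[C@@]2(O[Si](CC)(CC)CC)[C@H](C=O)OC(=O)[C@@H]2C | intermediate
29 | 14-membered macrocycle ((5E)-enoate, (10Z)- and (13Z)-alkenes, C1–C2 epoxide, 7,8-lactone) | C3C[C@@H]1O[C@@]1(C)/C=C\C/C(COC(=O)N(C)C)=C/[C@H](O[Si](CC)(CC)CC)[C@@]2(O[Si](CC)(CC)CC)[C@H](/C=C3/C(=O)OCC=C)OC(=O)[C@@H]2C | intermediate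
30 | cyclic 2-(dimethyliminio)-1,3-dioxolane at C11/C20 with O2–BF3 alkoxide | C1C[C@]2(COC(=[N+](C)C)O2)[C@@H]3[C@H](O[Si](CC)(CC)CC)[C@@]4(O[Si](CC)(CC)CC)[C@H](/C=C(/C(=O)OCC=C)CC[C@H](O[B-](F)(F)F)[C@@]3(C)C=1)OC(=O)[C@@H]4C | intermediate (not isolated)
31 | briarane core: 2-hydroxy, 11,20-cyclic carbonate, 13-ene, 8,9-bis-OTES, allyl 16-oate | C1C[C@]2(COC(=O)O2)[C@@H]3[C@H](O[Si](CC)(CC)CC)[C@@]4(O[Si](CC)(CC)CC)[C@H](/C=C(/C(=O)OCC=C)CC[C@H](O)[C@@]3(C)C=1)OC(=O)[C@@H]4C | intermediate
32 | 2,11,20-triol (11,20-diol freed) | C1C[C@](O)(CO)[C@@H]3[C@H](O[Si](CC)(CC)CC)[C@@]4(O[Si](CC)(CC)CC)[C@H](/C=C(/C(=O)OCC=C)CC[C@H](O)[C@@]3(C)C=1)OC(=O)[C@@H]4C | intermediate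
33 | 20-O-tosylate of 32 | C1C[C@](O)(COS(=O)(=O)c5ccc(C)cc5)[C@@H]3[C@H](O[Si](CC)(CC)CC)[C@@]4(O[Si](CC)(CC)CC)[C@H](/C=C(/C(=O)OCC=C)CC[C@H](O)[C@@]3(C)C=1)OC(=O)[C@@H]4C | intermediate (not isolated)
34 | 11,20-epoxide (8,9-bis-OTES, 2-OH) | C1C[C@]2(CO2)[C@@H]3[C@H](O[Si](CC)(CC)CC)[C@@]4(O[Si](CC)(CC)CC)[C@H](/C=C(/C(=O)OCC=C)CC[C@H](O)[C@@]3(C)C=1)OC(=O)[C@@H]4C | intermediate
35 | 11,20-epoxy 2,8,9-triol | C1C[C@]2(CO2)[C@@H]3[C@H](O)[C@@]4(O)[C@H](/C=C(/C(=O)OCC=C)CC[C@H](O)[C@@]3(C)C=1)OC(=O)[C@@H]4C | intermediate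
36 | 2,9-diacetate | C1C[C@]2(CO2)[C@@H]3[C@H](OC(C)=O)[C@@]4(O)[C@H](/C=C(/C(=O)OCC=C)CC[C@H](OC(C)=O)[C@@]3(C)C=1)OC(=O)[C@@H]4C | intermediate
37 | 12α-hydroxy 2,9-diacetate | C1[C@@H](O)[C@]2(CO2)[C@@H]3[C@H](OC(C)=O)[C@@]4(O)[C@H](/C=C(/C(=O)OCC=C)CC[C@H](OC(C)=O)[C@@]3(C)C=1)OC(=O)[C@@H]4C | intermediate
38 | 13,14-osmate ester (hexavalent osmium, TMEDA complex), 12-OH free | CN(C)CCN(C)C.O=[Os]5(=O)O[C@H]1[C@@H](O)[C@]2(CO2)[C@@H]3[C@H](OC(C)=O)[C@@]4(O)[C@H](/C=C(/C(=O)OCC=C)CC[C@H](OC(C)=O)[C@@]3(C)[C@H]1O5)OC(=O)[C@@H]4C | intermediate (not isolated)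
39 | 12-O-triethylsilyl osmate ester | CN(C)CCN(C)C.O=[Os]5(=O)O[C@H]1[C@@H](O[Si](CC)(CC)CC)[C@]2(CO2)[C@@H]3[C@H](OC(C)=O)[C@@]4(O)[C@H](/C=C(/C(=O)OCC=C)CC[C@H](OC(C)=O)[C@@]3(C)[C@H]1O5)OC(=O)[C@@H]4C | intermediate (not isolated)
40 | 12-O-triethylsilyl 13α,14α-diol | O[C@H]1[C@@H](O[Si](CC)(CC)CC)[C@]2(CO2)[C@@H]3[C@H](OC(C)=O)[C@@]4(O)[C@H](/C=C(/C(=O)OCC=C)CC[C@H](OC(C)=O)[C@@]3(C)[C@H]1O)OC(=O)[C@@H]4C | intermediate
41 | 2,9,13,14-tetraacetate 12-O-triethylsilyl ether | CC(=O)O[C@H]1[C@@H](O[Si](CC)(CC)CC)[C@]2(CO2)[C@@H]3[C@H](OC(C)=O)[C@@]4(O)[C@H](/C=C(/C(=O)OCC=C)CC[C@H](OC(C)=O)[C@@]3(C)[C@H]1OC(C)=O)OC(=O)[C@@H]4C | intermediate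
42 | 12-hydroxy tetraacetate, allyl 16-oate | CC(=O)O[C@H]1[C@@H](O)[C@]2(CO2)[C@@H]3[C@H](OC(C)=O)[C@@]4(O)[C@H](/C=C(/C(=O)OCC=C)CC[C@H](OC(C)=O)[C@@]3(C)[C@H]1OC(C)=O)OC(=O)[C@@H]4C | intermediate
43 | 16-oic acid | CC(=O)O[C@H]1[C@@H](O)[C@]2(CO2)[C@@H]3[C@H](OC(C)=O)[C@@]4(O)[C@H](/C=C(/C(O)=O)CC[C@H](OC(C)=O)[C@@]3(C)[C@H]1OC(C)=O)OC(=O)[C@@H]4C | intermediate
44 | mixed isobutyl carbonic anhydride of 43 | CC(=O)O[C@H]1[C@@H](O)[C@]2(CO2)[C@@H]3[C@H](OC(C)=O)[C@@]4(O)[C@H](/C=C(/C(=O)OC(=O)OCC(C)C)CC[C@H](OC(C)=O)[C@@]3(C)[C@H]1OC(C)=O)OC(=O)[C@@H]4C | intermediate (not isolated)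
45 | 16-alcohol (16-hydroxy analogue of the target) | CC(=O)O[C@H]1[C@@H](O)[C@]2(CO2)[C@@H]3[C@H](OC(C)=O)[C@@]4(O)[C@H](/C=C(/CO)CC[C@H](OC(C)=O)[C@@]3(C)[C@H]1OC(C)=O)OC(=O)[C@@H]4C | intermediate
46 | CNP0330408.1 (1S,2S,5E,7S,8S,9S,10S,11R,12R,13S,14R,17R) | CC(=O)O[C@H]1[C@@H](O)[C@]2(CO2)[C@@H]2[C@H](OC(C)=O)[C@@]3(O)[C@H](/C=C(/CCl)CC[C@H](OC(C)=O)[C@@]2(C)[C@H]1OC(C)=O)OC(=O)[C@@H]3C | target

**Summary**

Total step count: 33. Longest linear sequence: 26 steps (steps 8–33, from but-2-yne-1,4-diol); the epoxide fragment (steps 1–3) and the vinyl iodide fragment (steps 4–7) join at steps 17 and 13.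

Three steps most likely to fail:

1. Step 22 (key step). The ionised vinyl epoxide may undergo a 1,2-hydride shift (Meinwald-type rearrangement) or proton loss before the alkene arrives, the cation may be trapped by another oxygen, or a boat-like folding may give the C10 epimer. Fallback: the same Lewis-acid epoxide–alkene cyclisation is run on the open chain, where only the six-membered ring has to close. Starting from 25, BF3·OEt2 at −78 °C and aqueous NaHCO3 should give the open-chain cyclohexene carbonate F1. Alkylation of sodium allyl diethylphosphonoacetate with its bromide gives the phosphonate F2, DDQ removes the PMB group to give the primary alcohol F3, and TEMPO/PhI(OAc)2 (selective for the primary hydroxyl beside the free 2-OH) gives the aldehyde F4. Horner–Wadsworth–Emmons ring closure of the ten-membered ring (LiCl, i-Pr2NEt, MeCN, high dilution) then returns to the route at 31.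

2. Step 21. The α-acyloxy aldehyde may epimerise at C7 or lose the 8-silyloxy group by β-elimination under base, may oligomerise, or may give the wrong alkene geometry. Fallback: a base-free intramolecular Wittig reaction of a stabilised ylide. Starting from 25, DDQ gives the bromo alcohol F5. Heating with allyl (triphenylphosphoranylidene)acetate (2.2 equiv, the second equivalent acting as base) C-alkylates the ylide and gives the α-substituted stabilised hydroxy ylide F6. Dess–Martin oxidation in the presence of the ylide under high dilution (CH2Cl2 then toluene, 60 °C) lets the aldehyde be consumed as it forms by intramolecular Wittig olefination, which returns to the route at 29.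

3. Step 15. Methyl iodide may approach the lactone enolate from the face of the C9 side chain (poor or reversed facial selectivity), so that the C17 epimer forms. Fallback: the centre is set by protonation instead of alkylation. Starting from 21, the alkylation is taken to the 17-epimeric methyl lactone F7; its lithium enolate (LiN(i-Pr)2, THF, −78 °C) is then protonated kinetically with 2,6-di-tert-butyl-4-methylphenol. The proton should enter from the face that the methyl group had used, which returns to the route at 22.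

Further compounds
F1 | step 22 | open-chain cyclohexene 11,20-carbonate (C1–C10 bond formed; C2-hydroxy C4-bromide chain on C1) | C1C[C@]2(COC(=O)O2)[C@H]([C@H](O[Si](CC)(CC)CC)[C@@]3(O[Si](CC)(CC)CC)[C@H](COCc4ccc(OC)cc4)OC(=O)[C@@H]3C)[C@]([C@@H](O)CCBr)(C)C=1
F2 | step 22 | allyl phosphonoacetate of F1 | C1C[C@]2(COC(=O)O2)[C@H]([C@H](O[Si](CC)(CC)CC)[C@@]3(O[Si](CC)(CC)CC)[C@H](COCc4ccc(OC)cc4)OC(=O)[C@@H]3C)[C@]([C@@H](O)CCC(C(=O)OCC=C)P(=O)(OCC)OCC)(C)C=1
F3 | step 22 | C6 primary alcohol of F2 | C1C[C@]2(COC(=O)O2)[C@H]([C@H](O[Si](CC)(CC)CC)[C@@]3(O[Si](CC)(CC)CC)[C@H](CO)OC(=O)[C@@H]3C)[C@]([C@@H](O)CCC(C(=O)OCC=C)P(=O)(OCC)OCC)(C)C=1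
F4 | step 22 | C6 aldehyde of F3 | C1C[C@]2(COC(=O)O2)[C@H]([C@H](O[Si](CC)(CC)CC)[C@@]3(O[Si](CC)(CC)CC)[C@H](C=O)OC(=O)[C@@H]3C)[C@]([C@@H](O)CCC(C(=O)OCC=C)P(=O)(OCC)OCC)(C)C=1
F5 | step 21 | bromo alcohol (25 without the PMB group) | BrCC[C@@H]1O[C@@]1(C)/C=C\C/C(COC(=O)N(C)C)=C/[C@H](O[Si](CC)(CC)CC)[C@@]2(O[Si](CC)(CC)CC)[C@H](CO)OC(=O)[C@@H]2C
F6 | step 21 | α-substituted allyl (triphenylphosphoranylidene)acetate with free C6 alcohol | C=CCOC(=O)C(CC[C@@H]1O[C@@]1(C)/C=C\C/C(COC(=O)N(C)C)=C/[C@H](O[Si](CC)(CC)CC)[C@@]2(O[Si](CC)(CC)CC)[C@H](CO)OC(=O)[C@@H]2C)=P(c3ccccc3)(c3ccccc3)c3ccccc3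
F7 | step 15 | C17 epimer of 22 | ClCC/C(COC(=O)N(C)C)=C/[C@H](O[Si](CC)(CC)CC)[C@@]1(O[Si](CC)(CC)CC)[C@H](COCc2ccc(OC)cc2)OC(=O)[C@H]1C
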